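**Retrosynthetic overview**
1. Target ⇐ hydrogenolysis of three benzyl ethers ⇐ reductive excision (Raney Ni) of a temporary sulfur bridge that joins the C3 methyl carbon to the ortho carbon of the C2 aryl ring.
2. Bridged tricycle ⇐ lactol: intramolecular Friedel–Crafts attack of the S-tethered arene on the C2 oxocarbenium ion makes the aryl–C2 bond and the C2 stereocentre.
3. Enabling feature: on the oxolane ring the C3 methyl group is cis to the C2 aryl group, and both the methyl carbon and the aryl ortho carbon are C–H in the target. One sulfur atom can therefore tie them into a thiochromane ring cis-fused to the oxolane across C2–C3 and be removed afterwards.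
4. Lactol ⇐ α-benzyloxy lactone + chloromethyl aryl sulfide (ketene acetal alkylation anti to the C4 methyl sets C3) ⇐ anti-crotylation of O-benzylvanillin, dihydroxylation, oxidative lactonisation (sets C5 and C4).
5. Ring order: oxolane first (as the lactone), thiochromane second (key step), thiochromane then opened again.

Key step: step 8

Assumption: (R)-TRIP is taken to direct the crotyl group to the Re face of aldehyde 1 (giving the 1R,2R alcohol); should the opposite sense be found, the enantiomeric acid is used.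

**Step 1**
Reactants: 1 4-(benzyloxy)-3-methoxybenzaldehyde; 2 2-[(2E)-but-2-en-1-yl]-4,4,5,5-tetramethyl-1,3,2-dioxaborolane
Product: 4 (1R,2R)-1-[4-(benzyloxy)-3-methoxyphenyl]-2-methylbut-3-en-1-ol, via boronate ester 3 (not isolated)
Conditions: (R)-TRIP [(R)-3,3'-bis(2,4,6-triisopropylphenyl)-1,1'-binaphthyl-2,2'-diyl hydrogen phosphate] (5 mol%), 4 Å MS, toluene, −30 °C; then aq. NaHCO3
Reagents that add atoms: none
Why: Chiral-phosphoric-acid-catalysed crotylboration through a closed chair transition state, in which the E-boronate should give the anti adduct and the acid should select the Re face of the aldehyde, so that C5 and C4 of the target are both set here.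

**Step 2**
Reactants: 4 (1R,2R)-1-[4-(benzyloxy)-3-methoxyphenyl]-2-methylbut-3-en-1-ol
Product: 5 (2RS,3S,4R)-4-[4-(benzyloxy)-3-methoxyphenyl]-3-methylbutane-1,2,4-triol
Conditions: OsO4 (2 mol%), NMO (1.5 equiv), acetone–H2O 4:1, rt; aq. Na2SO3
Reagents that add atoms: osmium tetroxide OsO4 (catalytic oxygen carrier), O=[Os](=O)(=O)=O; N-methylmorpholine N-oxide, C[N+]1([O-])CCOCC1; water, O
Why: Upjohn dihydroxylation of the monosubstituted alkene, which is far more reactive toward OsO4 than the arenes; the new carbinol centre may form as a mixture because this carbon is made planar again in step 6.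

**Step 3**
Reactants: 5 (2RS,3S,4R)-4-[4-(benzyloxy)-3-methoxyphenyl]-3-methylbutane-1,2,4-triol
Product: 7 (3RS,4R,5R)-5-[4-(benzyloxy)-3-methoxyphenyl]-3-hydroxy-4-methyloxolan-2-one, via lactol 6 (not isolated)
Conditions: TEMPO (0.2 equiv), PhI(OAc)2 (2.5 equiv), CH2Cl2, rt
Reagents that add atoms: none
Why: TEMPO/PhI(OAc)2 oxidative lactonisation, in which the oxoammonium salt should oxidise the primary alcohol selectively, the hydroxy aldehyde should close to the five-membered lactol 6 with the benzylic hydroxyl, and 6 should be oxidised on to the lactone.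

**Step 4**
Reactants: 7 (3RS,4R,5R)-5-[4-(benzyloxy)-3-methoxyphenyl]-3-hydroxy-4-methyloxolan-2-one
Product: 8 (3RS,4S,5R)-3-(benzyloxy)-5-[4-(benzyloxy)-3-methoxyphenyl]-4-methyloxolan-2-one
Conditions: BnBr (3 equiv), Ag2O (2 equiv), CH2Cl2, rt, dark
Reagents that add atoms: benzyl bromide, BrCc1ccccc1
Why: Ag2O-mediated Williamson etherification of the α-hydroxy lactone under non-basic conditions, so that the lactone ring should stay closed (the C4 descriptor changes only through the priority rules).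

**Step 5**
Reactants: 9 2-(benzyloxy)-4-bromo-1-methoxybenzene
Product: 12 2-(benzyloxy)-4-[(chloromethyl)sulfanyl]-1-methoxybenzene, via aryllithium 10 (not isolated), via lithium arenethiolate 11 (not isolated)
Conditions: n-BuLi (1.05 equiv), THF, −78 °C; S8 (1.0 equiv S), −78 → 0 °C; then added to BrCH2Cl (10 equiv), THF, 0 °C → rt
Reagents that add atoms: sulfur S8, S1SSSSSSS1; bromochloromethane, ClCBr
Why: Bromine–lithium exchange, insertion of sulfur into the C–Li bond and SN2 alkylation of the thiolate at the C–Br end of BrCH2Cl, where bromide is the better leaving group and the excess dihalide should suppress the dithioacetal.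

**Step 6**
Reactants: 8 (3RS,4S,5R)-3-(benzyloxy)-5-[4-(benzyloxy)-3-methoxyphenyl]-4-methyloxolan-2-one; 12 2-(benzyloxy)-4-[(chloromethyl)sulfanyl]-1-methoxybenzene
Product: 15 (3S,4S,5R)-3-(benzyloxy)-5-[4-(benzyloxy)-3-methoxyphenyl]-3-({[3-(benzyloxy)-4-methoxyphenyl]sulfanyl}methyl)-4-methyloxolan-2-one, via lithium enolate 13 (not isolated), via silyl ketene acetal 14 (not isolated)
Conditions: LiN(iPr)2 (1.1 equiv), THF, −78 °C; Me3SiCl (1.3 equiv), −78 → 0 °C; solvent change to CH2Cl2; 12 (1.3 equiv), ZnBr2 (10 mol%), rt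
Reagents that add atoms: none
Why: Lewis-acid-mediated (arylthio)methylation of an O-silyl ketene acetal by an α-chloro sulfide through its thionium ion; both C3 epimers of 8 give the same planar ketene acetal, and the electrophile should add anti to the adjacent C4 methyl group, which sets the quaternary C3 centre with the CH2S arm trans to that methyl and the oxygen cis to it.

**Step 7**
Reactants: 15 (3S,4S,5R)-3-(benzyloxy)-5-[4-(benzyloxy)-3-methoxyphenyl]-3-({[3-(benzyloxy)-4-methoxyphenyl]sulfanyl}methyl)-4-methyloxolan-2-one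
Product: 17 (2RS,3S,4S,5R)-3-(benzyloxy)-5-[4-(benzyloxy)-3-methoxyphenyl]-3-({[3-(benzyloxy)-4-methoxyphenyl]sulfanyl}methyl)-4-methyloxolan-2-ol, via aluminium acetal 16 (not isolated)
Conditions: iBu2AlH (1.2 equiv), CH2Cl2, −78 °C; MeOH, then aq. KNaC4H4O6
Reagents that add atoms: none
Why: Partial reduction of a lactone with iBu2AlH, in which the tetrahedral aluminium acetal should be stable at −78 °C and release the lactol (both anomers, of no consequence) on work-up while sulfide and benzyl ethers stay untouched.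

**Step 8**
Reactants: 17 (2RS,3S,4S,5R)-3-(benzyloxy)-5-[4-(benzyloxy)-3-methoxyphenyl]-3-({[3-(benzyloxy)-4-methoxyphenyl]sulfanyl}methyl)-4-methyloxolan-2-ol
Product: 19 (2R,3S,3aS,9bR)-3a,7-bis(benzyloxy)-2-[4-(benzyloxy)-3-methoxyphenyl]-8-methoxy-3-methyl-2,3,3a,9b-tetrahydro-4H-furo[3,2-c]thiochromene, via oxocarbenium ion 18 (not isolated)
Conditions: BF3·OEt2 (1.5 equiv), 4 Å MS, CH2Cl2 (0.01 M), −78 → −20 °C; Et3N
Reagents that add atoms: none
Why: BF3 should ionise the lactol to the cyclic oxocarbenium ion 18, which the tethered arene attacks at C2 in an intramolecular Friedel–Crafts alkylation followed by loss of a proton; the closest known reaction type is the intramolecular C-arylation of furanosyl and pyranosyl oxocarbenium ions by tethered benzyl-type arenes (an oxa-Pictet–Spengler-like closure). The new six-membered thiochromane ring closes in the 6-exo-trig mode with respect to the C=O+ bond (6-endo with respect to the arene), a favoured geometry. The C2 stereocentre is controlled by the tether: the CH2–S arm on C3 can deliver the arene only to the face of C2 on which it stands, so the 6/5 ring fusion should be cis and the aryl group should end cis to the C3 carbon substituent, trans to the C3 benzyloxy group and 2,5-cis to the C5 aryl group. Regioselectivity on the arene is needed and is secured because only the two carbons ortho to sulfur can close a six-membered ring, and of these the one para to the benzyloxy group is strongly activated and unhindered whereas the other lies between S and OBn. Chemoselectivity is expected at low temperature and high dilution over attack by the phenyl ring of the C3 benzyl ether (orders of magnitude less nucleophilic), over S-attack (a strained four-membered sulfonium, reversible) and over ionisation at C5 (which would re-close to the favoured 4,5-trans oxolane).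

**Step 9**
Reactants: 19 (2R,3S,3aS,9bR)-3a,7-bis(benzyloxy)-2-[4-(benzyloxy)-3-methoxyphenyl]-8-methoxy-3-methyl-2,3,3a,9b-tetrahydro-4H-furo[3,2-c]thiochromene
Product: 20 (2R,3S,4S,5R)-3-(benzyloxy)-2,5-bis[4-(benzyloxy)-3-methoxyphenyl]-3,4-dimethyloxolane
Conditions: Raney Ni (W-2, deactivated by reflux in acetone, excess), EtOH–THF, rt → 40 °C
Reagents that add atoms: none
Why: Raney nickel desulfurisation should hydrogenolyse the aryl C–S and the alkyl C–S bond, turning the bridge CH2 into the C3 methyl group and the aryl carbon into C–H without touching a stereocentre; the deactivated catalyst at or below 40 °C is expected to spare the benzylic C–O bonds, and any O-benzyl group lost here is removed in step 10 anyway.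

**Step 10**
Reactants: 20 (2R,3S,4S,5R)-3-(benzyloxy)-2,5-bis[4-(benzyloxy)-3-methoxyphenyl]-3,4-dimethyloxolane
Product: 21 (2R,3S,4S,5R)-2,5-bis(4-hydroxy-3-methoxyphenyl)-3,4-dimethyloxolan-3-ol
Conditions: H2 (1 atm), Pd(OH)2/C, EtOAc–EtOH 1:1, rt
Reagents that add atoms: none
Why: Catalytic hydrogenolysis of the two aryl benzyl ethers and the tertiary alkyl benzyl ether under neutral conditions at 1 atm, where the oxolane C–O bonds (cleaved only with acid or under forcing conditions) and all four stereocentres should be retained.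

**Compound list**
1 | 4-(benzyloxy)-3-methoxybenzaldehyde | O=Cc1ccc(OCc2ccccc2)c(OC)c1 | starting material
2 | 2-[(2E)-but-2-en-1-yl]-4,4,5,5-tetramethyl-1,3,2-dioxaborolane | C/C=C/CB1OC(C)(C)C(C)(C)O1 | starting material
3 | 2-{[(1R,2R)-1-[4-(benzyloxy)-3-methoxyphenyl]-2-methylbut-3-en-1-yl]oxy}-4,4,5,5-tetramethyl-1,3,2-dioxaborolane | C=C[C@@H](C)[C@@H](OB1OC(C)(C)C(C)(C)O1)c1ccc(OCc2ccccc2)c(OC)c1 | intermediate
4 | (1R,2R)-1-[4-(benzyloxy)-3-methoxyphenyl]-2-methylbut-3-en-1-ol | C=C[C@@H](C)[C@@H](O)c1ccc(OCc2ccccc2)c(OC)c1 | intermediate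
5 | (2RS,3S,4R)-4-[4-(benzyloxy)-3-methoxyphenyl]-3-methylbutane-1,2,4-triol | OCC(O)[C@@H](C)[C@@H](O)c1ccc(OCc2ccccc2)c(OC)c1 | intermediate
6 | (2RS,3RS,4R,5R)-5-[4-(benzyloxy)-3-methoxyphenyl]-4-methyloxolane-2,3-diol | OC1O[C@@H](c2ccc(OCc3ccccc3)c(OC)c2)[C@H](C)C1O | intermediate
7 | (3RS,4R,5R)-5-[4-(benzyloxy)-3-methoxyphenyl]-3-hydroxy-4-methyloxolan-2-one | O=C1O[C@@H](c2ccc(OCc3ccccc3)c(OC)c2)[C@H](C)C1O | intermediate
8 | (3RS,4S,5R)-3-(benzyloxy)-5-[4-(benzyloxy)-3-methoxyphenyl]-4-methyloxolan-2-one | O=C1O[C@@H](c2ccc(OCc3ccccc3)c(OC)c2)[C@H](C)C1OCc1ccccc1 | intermediate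
9 | 2-(benzyloxy)-4-bromo-1-methoxybenzene | COc1ccc(Br)cc1OCc1ccccc1 | starting material
10 | [3-(benzyloxy)-4-methoxyphenyl]lithium | [Li]c1ccc(OC)c(OCc2ccccc2)c1 | intermediate
11 | lithium 3-(benzyloxy)-4-methoxybenzenethiolate | [Li]Sc1ccc(OC)c(OCc2ccccc2)c1 | intermediate
12 | 2-(benzyloxy)-4-[(chloromethyl)sulfanyl]-1-methoxybenzene | ClCSc1ccc(OC)c(OCc2ccccc2)c1 | intermediate
13 | lithium (4S,5R)-3-(benzyloxy)-5-[4-(benzyloxy)-3-methoxyphenyl]-4-methyl-4,5-dihydrofuran-2-olate | [Li]OC1=C(OCc2ccccc2)[C@@H](C)[C@H](c2ccc(OCc3ccccc3)c(OC)c2)O1 | intermediate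
14 | {[(4S,5R)-3-(benzyloxy)-5-[4-(benzyloxy)-3-methoxyphenyl]-4-methyl-4,5-dihydrofuran-2-yl]oxy}trimethylsilane | C[Si](C)(C)OC1=C(OCc2ccccc2)[C@@H](C)[C@H](c2ccc(OCc3ccccc3)c(OC)c2)O1 | intermediate
15 | (3S,4S,5R)-3-(benzyloxy)-5-[4-(benzyloxy)-3-methoxyphenyl]-3-({[3-(benzyloxy)-4-methoxyphenyl]sulfanyl}methyl)-4-methyloxolan-2-one | O=C1O[C@@H](c2ccc(OCc3ccccc3)c(OC)c2)[C@H](C)[C@@]1(OCc1ccccc1)CSc1ccc(OC)c(OCc2ccccc2)c1 | intermediate
16 | diisobutylaluminium acetal of lactol 17 | CC(C)C[Al](CC(C)C)OC1O[C@@H](c2ccc(OCc3ccccc3)c(OC)c2)[C@H](C)[C@@]1(OCc1ccccc1)CSc1ccc(OC)c(OCc2ccccc2)c1 | intermediate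
17 | (2RS,3S,4S,5R)-3-(benzyloxy)-5-[4-(benzyloxy)-3-methoxyphenyl]-3-({[3-(benzyloxy)-4-methoxyphenyl]sulfanyl}methyl)-4-methyloxolan-2-ol | OC1O[C@@H](c2ccc(OCc3ccccc3)c(OC)c2)[C@H](C)[C@@]1(OCc1ccccc1)CSc1ccc(OC)c(OCc2ccccc2)c1 | intermediate
18 | (3S,4S,5R)-3-(benzyloxy)-5-[4-(benzyloxy)-3-methoxyphenyl]-3-({[3-(benzyloxy)-4-methoxyphenyl]sulfanyl}methyl)-4-methyl-4,5-dihydro-3H-furan-1-ium (cyclic oxocarbenium ion) | C1=[O+][C@@H](c2ccc(OCc3ccccc3)c(OC)c2)[C@H](C)[C@@]1(OCc1ccccc1)CSc1ccc(OC)c(OCc2ccccc2)c1 | intermediate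
19 | (2R,3S,3aS,9bR)-3a,7-bis(benzyloxy)-2-[4-(benzyloxy)-3-methoxyphenyl]-8-methoxy-3-methyl-2,3,3a,9b-tetrahydro-4H-furo[3,2-c]thiochromene | COc1c(OCc4ccccc4)cc3c(c1)[C@H]2O[C@@H](c5ccc(OCc6ccccc6)c(OC)c5)[C@H](C)[C@]2(CS3)OCc2ccccc2 | intermediate
20 | (2R,3S,4S,5R)-3-(benzyloxy)-2,5-bis[4-(benzyloxy)-3-methoxyphenyl]-3,4-dimethyloxolane | COc1cc([C@H]2O[C@@H](c3ccc(OCc4ccccc4)c(OC)c3)[C@H](C)[C@]2(C)OCc2ccccc2)ccc1OCc1ccccc1 | intermediate
21 | (2R,3S,4S,5R)-2,5-bis(4-hydroxy-3-methoxyphenyl)-3,4-dimethyloxolan-3-ol | COc1cc([C@H]2O[C@@H](c3ccc(O)c(OC)c3)[C@H](C)[C@]2(C)O)ccc1O | target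

**Step count**
Total: 10 steps. Longest linear sequence: 9 steps (steps 1–4 and 6–10); step 5 prepares the sulfur fragment.

**Steps most likely to fail**

Step 8 (key step). The oxocarbenium ion may be consumed by pathways other than attack of the tethered arene at the intended carbon: capture by the phenyl ring of the C3 benzyl ether, closure onto the hindered ortho carbon, or acid-induced ionisation of the C5–O bond.

Step 6. C–C bond formation at the congested tetrasubstituted ketene acetal may be slow, so that Friedel–Crafts self-condensation of the electron-rich chloromethyl sulfide or protodesilylation of the ketene acetal takes over. The fallback makes the C–C bond and the C–S bond in separate events and sets out from 8. Its lithium enolate 13 is treated with monomeric formaldehyde (from cracked paraformaldehyde, THF, −78 °C), anti to the C4 methyl group, to give (3R,4S,5R)-3-(benzyloxy)-5-[4-(benzyloxy)-3-methoxyphenyl]-3-(hydroxymethyl)-4-methyloxolan-2-one F1. Sulfonylation (Tf2O, pyridine, CH2Cl2, −20 °C) should give [(3R,4S,5R)-3-(benzyloxy)-5-[4-(benzyloxy)-3-methoxyphenyl]-4-methyl-2-oxooxolan-3-yl]methyl trifluoromethanesulfonate F2, which cannot eliminate because C3 carries no hydrogen. SN2 displacement by lithium thiolate 11 (THF–DMF, 0 °C → rt) comes back to the route at 15.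

Step 9. Hydrogenolysis of the benzylic C–O bonds of the oxolane on nickel may compete with cleavage of the two C–S bonds. The fallback exchanges sulfur for selenium, whose bonds to carbon are cleaved under much milder conditions; it sets out from 9 and 8. Aryllithium 10 (from 9) is quenched with grey selenium to give lithium 3-(benzyloxy)-4-methoxybenzeneselenolate F3, which is alkylated with BrCH2Cl to 2-(benzyloxy)-4-[(chloromethyl)selanyl]-1-methoxybenzene F4. Reaction of F4 with ketene acetal 14 (from 8) and ZnBr2 should give (3S,4S,5R)-3-(benzyloxy)-5-[4-(benzyloxy)-3-methoxyphenyl]-3-({[3-(benzyloxy)-4-methoxyphenyl]selanyl}methyl)-4-methyloxolan-2-one F5. Reduction with iBu2AlH gives the lactol (2RS,3S,4S,5R)-3-(benzyloxy)-5-[4-(benzyloxy)-3-methoxyphenyl]-3-({[3-(benzyloxy)-4-methoxyphenyl]selanyl}methyl)-4-methyloxolan-2-ol F6, and BF3·OEt2 closes it to (2R,3S,3aS,9bR)-3a,7-bis(benzyloxy)-2-[4-(benzyloxy)-3-methoxyphenyl]-8-methoxy-3-methyl-2,3,3a,9b-tetrahydro-4H-furo[3,2-c]selenochromene F7. Nickel boride Ni2B, formed in the flask from NiCl2·6H2O and NaBH4 (MeOH–THF, 0 °C), should cleave both C–Se bonds within minutes, conditions under which benzylic ethers are inert. The fallback comes back to the route at 20.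

**Further compounds**
F1 | step 6 | (3R,4S,5R)-3-(benzyloxy)-5-[4-(benzyloxy)-3-methoxyphenyl]-3-(hydroxymethyl)-4-methyloxolan-2-one | O=C1O[C@@H](c2ccc(OCc3ccccc3)c(OC)c2)[C@H](C)[C@@]1(OCc1ccccc1)CO
F2 | step 6 | [(3R,4S,5R)-3-(benzyloxy)-5-[4-(benzyloxy)-3-methoxyphenyl]-4-methyl-2-oxooxolan-3-yl]methyl trifluoromethanesulfonate | O=C1O[C@@H](c2ccc(OCc3ccccc3)c(OC)c2)[C@H](C)[C@@]1(OCc1ccccc1)COS(=O)(=O)C(F)(F)F
F3 | step 9 | lithium 3-(benzyloxy)-4-methoxybenzeneselenolate | [Li][Se]c1ccc(OC)c(OCc2ccccc2)c1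
F4 | step 9 | 2-(benzyloxy)-4-[(chloromethyl)selanyl]-1-methoxybenzene | ClC[Se]c1ccc(OC)c(OCc2ccccc2)c1
F5 | step 9 | (3S,4S,5R)-3-(benzyloxy)-5-[4-(benzyloxy)-3-methoxyphenyl]-3-({[3-(benzyloxy)-4-methoxyphenyl]selanyl}methyl)-4-methyloxolan-2-one | O=C1O[C@@H](c2ccc(OCc3ccccc3)c(OC)c2)[C@H](C)[C@@]1(OCc1ccccc1)C[Se]c1ccc(OC)c(OCc2ccccc2)c1
F6 | step 9 | (2RS,3S,4S,5R)-3-(benzyloxy)-5-[4-(benzyloxy)-3-methoxyphenyl]-3-({[3-(benzyloxy)-4-methoxyphenyl]selanyl}methyl)-4-methyloxolan-2-ol | OC1O[C@@H](c2ccc(OCc3ccccc3)c(OC)c2)[C@H](C)[C@@]1(OCc1ccccc1)C[Se]c1ccc(OC)c(OCc2ccccc2)c1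
F7 | step 9 | (2R,3S,3aS,9bR)-3a,7-bis(benzyloxy)-2-[4-(benzyloxy)-3-methoxyphenyl]-8-methoxy-3-methyl-2,3,3a,9b-tetrahydro-4H-furo[3,2-c]selenochromene | COc1c(OCc4ccccc4)cc3c(c1)[C@H]2O[C@@H](c5ccc(OCc6ccccc6)c(OC)c5)[C@H](C)[C@]2(C[Se]3)OCc2ccccc2
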